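## Retrosynthetic overview

1. The target comes from hydrogenolysis of its heptadeca-O-benzyl ether, and that ether from one threefold copper-catalysed aryl ether closure. The feature used: in each fisetinidol unit (T, M, U) the ring oxygen O1 is an aryl ether joining the benzylic C2 to C8a of ring A, while C2, C3 and C4 are contiguous sp3 carbons. Cutting O1–C8a therefore opens ring C of all three units to a C2 alcohol and an ortho-bromide on ring A.
2. The open-chain tris(2-bromoaryl) triol comes from three C4–C4a bonds. Each is made by copper-catalysed opening of a trans-epoxide (C3–C4) by a 2-bromoaryl Grignard reagent, with inversion at C4. C3 comes from poly-D-leucine epoxidation of a chalcone and C2 from chelation-controlled Zn(BH4)2 reduction; C3–OH is then benzylated.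
3. The chalcones come from Claisen–Schmidt condensation of 3,4-dibenzyloxyacetophenone with aldehydes at C8, then C6, of penta-O-benzylcatechin and at C6 of the future ring A of unit M. Unit T is built first on that ring (an aryl iodide), which then serves as the Grignard partner that creates unit M.
4. Ring order: the pyran ring of the catechin unit comes from the chiral pool; no ring is formed until the key step; rings C of U, M and T are then formed together; deprotection follows.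

Key step: step 30

## Remarks

- Flavan numbering (C2, C3, C4, C4a, C8a; rings A, B, C) is used for the open-chain units. Abbreviations in names: Ar = 3,4-bis(benzyloxy)phenyl; ArBr = 4-(benzyloxy)-2-bromophenyl; cat = (2R,3S)-3,5,7,3',4'-penta-O-benzylcatechin core; TBDPS = tert-butyldiphenylsilyl.
- Assumption: 1-[3,4-bis(benzyloxy)phenyl]ethanone and 4-bromo-2-hydroxybenzaldehyde are purchased, and poly-D-leucine is made from D-leucine N-carboxyanhydride.
- C3 of each open-chain unit is carried as a benzyl ether. A silyl ether next to the C2 caesium alkoxide could migrate at 110 °C and expose C3–O to five-membered O-arylation; a benzyl ether cannot, and it falls in the final hydrogenolysis.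
- The 2-bromoaryl Grignard reagent 15 is made once (step 10) as a cold THF solution and serves both epoxide openings that install a ring A (steps 11 and 25). The branch that gives epoxide 31 (steps 19–24) is therefore run before step 10, and steps 11 and 25 are run side by side from the same batch.

## Route

Step 1
Reactants: 1 3-bromophenol
Product: 2 1-(benzyloxy)-3-bromobenzene
Conditions: BnBr, K2CO3, DMF, rt
Reagents that add atoms: benzyl bromide, BrCc1ccccc1
Why: Williamson ether synthesis on a simple phenoxide is reliable and leaves the aryl bromide untouched.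

Step 2
Reactants: 2 1-(benzyloxy)-3-bromobenzene
Product: 3 4-(benzyloxy)-2-bromo-1-iodobenzene
Conditions: NIS, CF3CO2H (cat.), MeCN, rt
Reagents that add atoms: N-iodosuccinimide, O=C1CCC(=O)N1I
Why: Electrophilic aromatic iodination goes para to the benzyloxy group, so that iodine (the future C4a) ends up ortho to bromine (the future C8a).

Step 3
Reactants: 4 (+)-catechin
Product: 6 3,5,7,3',4'-penta-O-benzyl-(+)-catechin, via tetra-O-benzylcatechin 5 (not isolated)
Conditions: BnBr, K2CO3, DMF, rt; then NaH, 0 °C → rt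
Reagents that add atoms: benzyl bromide, BrCc1ccccc1
Why: Williamson etherification of the four phenoxides (K2CO3) and then of the secondary C3 alkoxide (NaH) gives the fully benzylated flavan without touching C2 or C3.

Step 4
Reactants: 6 3,5,7,3',4'-penta-O-benzyl-(+)-catechin
Product: 7 8-bromo-cat
Conditions: NBS, CH2Cl2, −20 → 0 °C
Reagents that add atoms: N-bromosuccinimide, O=C1CCC(=O)N1Br
Why: Electrophilic aromatic bromination of the phloroglucinol-type ring A with one equivalent of NBS goes to C8, the position that reacts first in 5,7-di-O-benzylflavan-3-ol ethers.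

Step 5
Reactants: 7 8-bromo-cat
Product: 9 cat-8-carbaldehyde, via 8-lithio-cat 8 (not isolated)
Conditions: n-BuLi, THF, −78 °C; DMF, −78 → 0 °C; aq. NH4Cl
Reagents that add atoms: n-butyllithium, CCCC[Li] (lithium of 8); N,N-dimethylformamide, CN(C)C=O (formyl group of 9)
Why: Bromine–lithium exchange and trapping of the aryllithium with DMF (Bouveault aldehyde synthesis) puts the formyl group exactly where bromine was.

Step 6
Reactants: 9 cat-8-carbaldehyde; 10 1-[3,4-bis(benzyloxy)phenyl]ethanone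
Product: 11 (E)-1-Ar-3-(cat-8-yl)prop-2-en-1-one
Conditions: KOH, EtOH/THF, rt
Reagents that add atoms: none
Why: Claisen–Schmidt condensation (crossed aldol addition and dehydration) of the non-enolisable aldehyde with the methyl ketone gives the conjugated E-enone, as is usual for 2,4,6-trialkoxybenzaldehydes.

Step 7
Reactants: 11 (E)-1-Ar-3-(cat-8-yl)prop-2-en-1-one
Product: 12 Ar[(2S,3R)-3-(cat-8-yl)oxiran-2-yl]methanone
Conditions: poly-D-leucine, urea·H2O2, DBU, THF, rt
Reagents that add atoms: urea–hydrogen peroxide, NC(N)=O.OO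
Why: Juliá–Colonna epoxidation (hydroperoxide conjugate addition and ring closure on the polypeptide) gives the trans-epoxy ketone, and poly-D-leucine, the mirror image of the usual catalyst, selects the face that makes the α-carbon S (future C3) and the β-carbon R (future C4 before inversion).

Step 8
Reactants: 12 Ar[(2S,3R)-3-(cat-8-yl)oxiran-2-yl]methanone
Product: 13 anti epoxy alcohol of unit U with R carbinol carbon
Conditions: Zn(BH4)2, Et2O/THF, −30 °C; aq. NH4Cl
Reagents that add atoms: none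
Why: Chelation-controlled ketone reduction: zinc binds the carbonyl and oxirane oxygens and hydride enters anti to the oxirane C–C bond, which gives the anti epoxy alcohol and sets the future C2 as R.

Step 9
Reactants: 13 anti epoxy alcohol of unit U
Product: 14 TBDPS ether of 13
Conditions: TBDPSCl, imidazole, DMAP (cat.), DMF, rt
Reagents that add atoms: tert-butyl(chloro)diphenylsilane, CC(C)(C)[Si](Cl)(c1ccccc1)c1ccccc1
Why: Silyl ether formation under basic conditions masks the C2 hydroxyl without acid, which the electron-rich aryl epoxide would not survive, and the bulky silyl group is chosen because it resists 1,2-migration in step 12.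

Step 10
Reactants: 3 4-(benzyloxy)-2-bromo-1-iodobenzene
Product: 15 [4-(benzyloxy)-2-bromophenyl]magnesium chloride as a THF solution kept at −30 °C
Conditions: i-PrMgCl, THF, −30 °C
Reagents that add atoms: isopropylmagnesium chloride, CC(C)[Mg]Cl
Why: Iodine–magnesium exchange (halogen–metal exchange with an alkyl Grignard reagent) takes the iodide far faster than the bromide, and at −30 °C the 2-bromoaryl Grignard reagent should not eliminate to the aryne, so the solution can be divided at once between steps 11 and 25.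

Step 11
Reactants: 14 TBDPS ether of 13; 15 [4-(benzyloxy)-2-bromophenyl]magnesium chloride
Product: 16 open-chain unit U on cat C8 carrying C2–OTBDPS, free C3–OH and ArBr on C4 (2R,3S,4R)
Conditions: 15 (THF solution), CuI (10 mol%), −30 °C; then 14, −30 → 0 °C; aq. NH4Cl
Reagents that add atoms: none
Why: Copper-catalysed SN2 opening of the epoxide at its benzylic carbon by the aryl Grignard reagent (organocuprate epoxide opening) proceeds with inversion, which sets C4 of unit U, frees the C3 hydroxyl and keeps the ortho-bromide for the later ring closure.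

Step 12
Reactants: 16 open-chain unit U with free C3–OH
Product: 17 C3-O-benzyl ether of 16
Conditions: NaH, BnBr, Bu4NI (cat.), THF/DMF, 0 °C
Reagents that add atoms: benzyl bromide, BrCc1ccccc1
Why: Williamson etherification of the C3 alkoxide in the presence of excess benzyl bromide gives the ether that keeps C3–O out of the later arylation, the hindered silyl group on C2–O being too slow to migrate.

Step 13
Reactants: 17 C3-O-benzyl ether of 16
Product: 18 6-iodo derivative of 17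
Conditions: NIS, CH2Cl2, 0 °C
Reagents that add atoms: N-iodosuccinimide, O=C1CCC(=O)N1I
Why: Electrophilic aromatic iodination takes the only free position of the trialkoxy ring A of the catechin unit (C6), which is far more nucleophilic than the other arenes.

Step 14
Reactants: 18 6-iodo derivative of 17
Product: 20 6-formyl derivative of 17, via 6-chloromagnesio derivative 19 (not isolated)
Conditions: i-PrMgCl·LiCl, THF, 0 °C → rt; DMF; aq. NH4Cl
Reagents that add atoms: isopropylmagnesium chloride–lithium chloride, CC(C)[Mg]Cl.[Li+].[Cl-] (magnesium and chlorine of 19); N,N-dimethylformamide, CN(C)C=O (formyl group of 20)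
Why: Iodine–magnesium exchange is much faster at the aryl iodide than at the aryl bromide of unit U, and formylation of the aryl Grignard reagent with DMF (Bouveault aldehyde synthesis) gives the C6 aldehyde.

Step 15
Reactants: 20 6-formyl derivative of 17; 10 1-[3,4-bis(benzyloxy)phenyl]ethanone
Product: 21 (E)-enone at C6 of the catechin unit
Conditions: KOH, EtOH/THF, rt → 40 °C
Reagents that add atoms: none
Why: Claisen–Schmidt condensation works as in step 6, since silyl and benzyl ethers and aryl bromide are stable to ethanolic hydroxide.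

Step 16
Reactants: 21 (E)-enone at C6
Product: 22 trans-epoxy ketone of unit M (α-carbon S and β-carbon R)
Conditions: poly-D-leucine, urea·H2O2, DBU, THF, rt
Reagents that add atoms: urea–hydrogen peroxide, NC(N)=O.OO
Why: Juliá–Colonna epoxidation under catalyst control gives the same absolute sense as in step 7, so the α-carbon becomes C3 (S) of unit M.

Step 17
Reactants: 22 trans-epoxy ketone of unit M
Product: 23 anti epoxy alcohol of unit M with R carbinol carbon
Conditions: Zn(BH4)2, Et2O/THF, −30 °C; aq. NH4Cl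
Reagents that add atoms: none
Why: Chelation-controlled reduction as in step 8 sets C2 of unit M anti to the oxirane oxygen.

Step 18
Reactants: 23 anti epoxy alcohol of unit M
Product: 24 TBDPS ether of 23
Conditions: TBDPSCl, imidazole, DMAP (cat.), DMF, rt
Reagents that add atoms: tert-butyl(chloro)diphenylsilane, CC(C)(C)[Si](Cl)(c1ccccc1)c1ccccc1
Why: Base-mediated silyl ether formation protects C2–OH of unit M and spares the acid-labile epoxide.

Step 19
Reactants: 25 4-bromo-2-hydroxybenzaldehyde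
Product: 26 4-bromo-2-hydroxy-5-iodobenzaldehyde
Conditions: NIS, TsOH (cat.), MeCN, rt
Reagents that add atoms: N-iodosuccinimide, O=C1CCC(=O)N1I
Why: Electrophilic aromatic iodination goes para to the phenol hydroxyl (C5), the ortho position between hydroxyl and bromine being shielded.

Step 20
Reactants: 26 4-bromo-2-hydroxy-5-iodobenzaldehyde
Product: 27 2-(benzyloxy)-4-bromo-5-iodobenzaldehyde
Conditions: BnBr, K2CO3, DMF, rt
Reagents that add atoms: benzyl bromide, BrCc1ccccc1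
Why: Williamson ether synthesis on the phenoxide gives the future ring A of unit M, with CHO at its C6, iodine at C4a and bromine at C8a.

Step 21
Reactants: 27 2-(benzyloxy)-4-bromo-5-iodobenzaldehyde; 10 1-[3,4-bis(benzyloxy)phenyl]ethanone
Product: 28 (E)-1-Ar-3-[2-(benzyloxy)-4-bromo-5-iodophenyl]prop-2-en-1-one
Conditions: KOH, EtOH/THF, rt
Reagents that add atoms: none
Why: Claisen–Schmidt condensation gives the E-chalcone of unit T; the aryl halides are inert to hydroxide at room temperature.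

Step 22
Reactants: 28 chalcone of unit T
Product: 29 Ar[(2S,3R)-3-[2-(benzyloxy)-4-bromo-5-iodophenyl]oxiran-2-yl]methanone
Conditions: poly-D-leucine, urea·H2O2, DBU, THF, rt
Reagents that add atoms: urea–hydrogen peroxide, NC(N)=O.OO
Why: Juliá–Colonna epoxidation of an ortho-alkoxy chalcone under catalyst control sets C3 (S) of unit T and the C4 centre that is inverted later.

Step 23
Reactants: 29 trans-epoxy ketone of unit T
Product: 30 anti epoxy alcohol of unit T with R carbinol carbon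
Conditions: Zn(BH4)2, Et2O/THF, −30 °C; aq. NH4Cl
Reagents that add atoms: none
Why: Chelation-controlled reduction as in step 8 sets C2 of unit T; aryl iodide and bromide are not reduced by the borohydride.

Step 24
Reactants: 30 anti epoxy alcohol of unit T
Product: 31 TBDPS ether of 30
Conditions: TBDPSCl, imidazole, DMAP (cat.), DMF, rt
Reagents that add atoms: tert-butyl(chloro)diphenylsilane, CC(C)(C)[Si](Cl)(c1ccccc1)c1ccccc1
Why: Silyl ether formation as in step 9.

Step 25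
Reactants: 31 TBDPS ether of 30; 15 [4-(benzyloxy)-2-bromophenyl]magnesium chloride
Product: 32 open-chain unit T on the iodoarene carrying C2–OTBDPS, free C3–OH and ArBr on C4 (2R,3S,4R)
Conditions: 15 (THF solution), CuI (10 mol%), −40 °C; then 31, −40 → −10 °C; aq. NH4Cl
Reagents that add atoms: none
Why: Copper-catalysed SN2 epoxide opening by the aryl Grignard reagent (organocuprate epoxide opening) with inversion sets C4 of unit T, and the aryl iodide of 31 survives because aryl–aryl iodine–magnesium exchange is slow at −40 °C without LiCl.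

Step 26
Reactants: 32 open-chain unit T with free C3–OH
Product: 33 C3-O-benzyl ether of 32
Conditions: NaH, BnBr, Bu4NI (cat.), THF/DMF, 0 °C
Reagents that add atoms: benzyl bromide, BrCc1ccccc1
Why: Williamson etherification as in step 12 fixes the C3 benzyl ether of unit T.

Step 27
Reactants: 33 C3-O-benzyl ether of 32; 24 TBDPS ether of 23
Product: 35 union product bearing the free C3 hydroxyl of unit M, via fragment T Grignard reagent 34 (not isolated)
Conditions: 33, i-PrMgCl·LiCl, THF, −30 °C; CuI (20 mol%), then 24, −30 → 0 °C; aq. NH4Cl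
Reagents that add atoms: isopropylmagnesium chloride–lithium chloride, CC(C)[Mg]Cl.[Li+].[Cl-] (magnesium and chlorine of 34)
Why: Iodine–magnesium exchange at the iodide ortho to bromine gives Grignard reagent 34, whose copper-catalysed SN2 opening of epoxide 24 at the benzylic carbon (organocuprate epoxide opening, inversion) forms the C4–C4a bond of unit M and sets its C4.

Step 28
Reactants: 35 union product with free C3–OH in unit M
Product: 36 fully protected open-chain compound with three C2–OTBDPS and three C3–OBn groups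
Conditions: NaH, BnBr, Bu4NI (cat.), THF/DMF, 0 °C
Reagents that add atoms: benzyl bromide, BrCc1ccccc1
Why: Williamson etherification as in step 12 gives the last C3 benzyl ether.

Step 29
Reactants: 36 fully protected open-chain compound
Product: 37 tris(2-bromoaryl) triol with free C2–OH in units T, M and U and C3–OBn throughout
Conditions: Bu4NF, AcOH, THF, rt → 40 °C
Reagents that add atoms: none
Why: Fluoride-mediated desilylation frees the three C2 hydroxyls, while benzyl ethers and aryl bromides are inert and the C3 benzyl ethers cannot migrate.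

Step 30
Reactants: 37 tris(2-bromoaryl) triol
Product: 38 heptadeca-O-benzyl tetramer with rings C of units T, M and U closed
Conditions: CuI (30 mol%), 1,10-phenanthroline (60 mol%), Cs2CO3, toluene, 110 °C
Reagents that add atoms: none
Why: Each free C2 hydroxyl is deprotonated by Cs2CO3 and gives a phenanthroline-ligated monovalent copper alkoxide, which adds oxidatively into the aryl bromide ortho to C4 on its own ring A and forms the O1–C8a bond by reductive elimination from trivalent copper. The closest known reaction is the copper-catalysed intramolecular Ullmann-type O-arylation of secondary alcohols with aryl bromides that gives chromans. Each of the three rings C closes in a six-membered mode through O1, C2, C3, C4, C4a and C8a with bromide leaving outside the ring, whereas any cross closure would need a ten-membered or a para-bridged ring. No stereocentre is formed or touched, because the C2–O, C3–O and C4–aryl bonds stay intact, so the (2R,3S,4-trans) triads set in steps 7, 8, 11, 16, 17, 22, 23, 25 and 27 pass unchanged into the chromans. The step needs C2–O over C3–O arylation, which the C3 benzyl ethers secure since they can neither be deprotonated nor migrate, and copper is preferred to palladium because its alkoxides are less prone to β-hydride elimination to the aryl ketone.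

Step 31
Reactants: 38 heptadeca-O-benzyl tetramer
Product: 39 CNP0263622.1
Conditions: H2 (1 atm), Pd(OH)2 on carbon, THF/MeOH, rt
Reagents that add atoms: none
Why: Heterogeneous hydrogenolysis cleaves all seventeen benzyl ethers to toluene and leaves the flavan C2–O1 bonds and the interflavan C4–aryl bonds intact under these mild conditions, as in routine proanthocyanidin deprotection.

## Compound list

1 | 3-bromophenol | Oc1cccc(Br)c1 | starting material
2 | 1-(benzyloxy)-3-bromobenzene | Brc1cccc(OCc2ccccc2)c1 | intermediate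
3 | 4-(benzyloxy)-2-bromo-1-iodobenzene | Ic1ccc(OCc2ccccc2)cc1Br | intermediate
4 | (+)-catechin, (2R,3S) | Oc1cc(O)c2c(c1)O[C@H](c1ccc(O)c(O)c1)[C@@H](O)C2 | starting material
5 | 5,7,3',4'-tetra-O-benzyl-(+)-catechin (free 3-OH) | c1c(OCc9ccccc9)c2c(cc1OCc9ccccc9)O[C@H](c1ccc(OCc9ccccc9)c(OCc9ccccc9)c1)[C@@H](O)C2 | intermediate (not isolated)
6 | 3,5,7,3',4'-penta-O-benzyl-(+)-catechin (cat) | c1c(OCc9ccccc9)c2c(cc1OCc9ccccc9)O[C@H](c1ccc(OCc9ccccc9)c(OCc9ccccc9)c1)[C@@H](OCc9ccccc9)C2 | intermediate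
7 | 8-bromo-cat | c1c(OCc9ccccc9)c2c(c(Br)c1OCc9ccccc9)O[C@H](c1ccc(OCc9ccccc9)c(OCc9ccccc9)c1)[C@@H](OCc9ccccc9)C2 | intermediate
8 | 8-lithio-cat | c1c(OCc9ccccc9)c2c(c([Li])c1OCc9ccccc9)O[C@H](c1ccc(OCc9ccccc9)c(OCc9ccccc9)c1)[C@@H](OCc9ccccc9)C2 | intermediate (not isolated)
9 | cat-8-carbaldehyde | c1c(OCc9ccccc9)c2c(c(C=O)c1OCc9ccccc9)O[C@H](c1ccc(OCc9ccccc9)c(OCc9ccccc9)c1)[C@@H](OCc9ccccc9)C2 | intermediate
10 | 1-[3,4-bis(benzyloxy)phenyl]ethanone | CC(=O)c1ccc(OCc2ccccc2)c(OCc2ccccc2)c1 | starting material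
11 | (E)-1-Ar-3-(cat-8-yl)prop-2-en-1-one | c1c(OCc9ccccc9)c2c(c(/C=C/C(=O)c3ccc(OCc9ccccc9)c(OCc9ccccc9)c3)c1OCc9ccccc9)O[C@H](c1ccc(OCc9ccccc9)c(OCc9ccccc9)c1)[C@@H](OCc9ccccc9)C2 | intermediate
12 | Ar[(2S,3R)-3-(cat-8-yl)oxiran-2-yl]methanone (trans-epoxy ketone) | c1c(OCc9ccccc9)c2c(c([C@H]3O[C@@H]3C(=O)c3ccc(OCc9ccccc9)c(OCc9ccccc9)c3)c1OCc9ccccc9)O[C@H](c1ccc(OCc9ccccc9)c(OCc9ccccc9)c1)[C@@H](OCc9ccccc9)C2 | intermediate
13 | anti epoxy alcohol of unit U (same epoxide as 12, carbinol carbon R) | c1c(OCc9ccccc9)c2c(c([C@H]3O[C@@H]3[C@H](O)c3ccc(OCc9ccccc9)c(OCc9ccccc9)c3)c1OCc9ccccc9)O[C@H](c1ccc(OCc9ccccc9)c(OCc9ccccc9)c1)[C@@H](OCc9ccccc9)C2 | intermediate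
14 | TBDPS ether of 13 | c1c(OCc9ccccc9)c2c(c([C@H]3O[C@@H]3[C@H](O[Si](c8ccccc8)(c8ccccc8)C(C)(C)C)c3ccc(OCc9ccccc9)c(OCc9ccccc9)c3)c1OCc9ccccc9)O[C@H](c1ccc(OCc9ccccc9)c(OCc9ccccc9)c1)[C@@H](OCc9ccccc9)C2 | intermediate
15 | [4-(benzyloxy)-2-bromophenyl]magnesium chloride (used as a cold THF solution) | Cl[Mg]c1ccc(OCc2ccccc2)cc1Br | intermediate
16 | open-chain unit U on cat C8, (2R,3S,4R): C2–OTBDPS, C3–OH, C4 bearing ArBr | c1c(OCc9ccccc9)c2c(c([C@H](c3ccc(OCc9ccccc9)cc3Br)[C@H](O)[C@H](O[Si](c8ccccc8)(c8ccccc8)C(C)(C)C)c3ccc(OCc9ccccc9)c(OCc9ccccc9)c3)c1OCc9ccccc9)O[C@H](c1ccc(OCc9ccccc9)c(OCc9ccccc9)c1)[C@@H](OCc9ccccc9)C2 | intermediate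
17 | C3-O-benzyl ether of 16 | c1c(OCc9ccccc9)c2c(c([C@H](c3ccc(OCc9ccccc9)cc3Br)[C@H](OCc9ccccc9)[C@H](O[Si](c8ccccc8)(c8ccccc8)C(C)(C)C)c3ccc(OCc9ccccc9)c(OCc9ccccc9)c3)c1OCc9ccccc9)O[C@H](c1ccc(OCc9ccccc9)c(OCc9ccccc9)c1)[C@@H](OCc9ccccc9)C2 | intermediate
18 | 6-iodo derivative of 17 | Ic1c(OCc9ccccc9)c2c(c([C@H](c3ccc(OCc9ccccc9)cc3Br)[C@H](OCc9ccccc9)[C@H](O[Si](c8ccccc8)(c8ccccc8)C(C)(C)C)c3ccc(OCc9ccccc9)c(OCc9ccccc9)c3)c1OCc9ccccc9)O[C@H](c1ccc(OCc9ccccc9)c(OCc9ccccc9)c1)[C@@H](OCc9ccccc9)C2 | intermediate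
19 | 6-chloromagnesio derivative of 17 | Cl[Mg]c1c(OCc9ccccc9)c2c(c([C@H](c3ccc(OCc9ccccc9)cc3Br)[C@H](OCc9ccccc9)[C@H](O[Si](c8ccccc8)(c8ccccc8)C(C)(C)C)c3ccc(OCc9ccccc9)c(OCc9ccccc9)c3)c1OCc9ccccc9)O[C@H](c1ccc(OCc9ccccc9)c(OCc9ccccc9)c1)[C@@H](OCc9ccccc9)C2 | intermediate (not isolated)
20 | 6-formyl derivative of 17 | O=Cc1c(OCc9ccccc9)c2c(c([C@H](c3ccc(OCc9ccccc9)cc3Br)[C@H](OCc9ccccc9)[C@H](O[Si](c8ccccc8)(c8ccccc8)C(C)(C)C)c3ccc(OCc9ccccc9)c(OCc9ccccc9)c3)c1OCc9ccccc9)O[C@H](c1ccc(OCc9ccccc9)c(OCc9ccccc9)c1)[C@@H](OCc9ccccc9)C2 | intermediate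
21 | (E)-enone at C6 (chalcone of unit M) | O=C(c4ccc(OCc9ccccc9)c(OCc9ccccc9)c4)/C=C/c1c(OCc9ccccc9)c2c(c([C@H](c3ccc(OCc9ccccc9)cc3Br)[C@H](OCc9ccccc9)[C@H](O[Si](c8ccccc8)(c8ccccc8)C(C)(C)C)c3ccc(OCc9ccccc9)c(OCc9ccccc9)c3)c1OCc9ccccc9)O[C@H](c1ccc(OCc9ccccc9)c(OCc9ccccc9)c1)[C@@H](OCc9ccccc9)C2 | intermediate
22 | trans-epoxy ketone of unit M (α-carbon S, β-carbon R) | O=C(c4ccc(OCc9ccccc9)c(OCc9ccccc9)c4)[C@H]5O[C@@H]5c1c(OCc9ccccc9)c2c(c([C@H](c3ccc(OCc9ccccc9)cc3Br)[C@H](OCc9ccccc9)[C@H](O[Si](c8ccccc8)(c8ccccc8)C(C)(C)C)c3ccc(OCc9ccccc9)c(OCc9ccccc9)c3)c1OCc9ccccc9)O[C@H](c1ccc(OCc9ccccc9)c(OCc9ccccc9)c1)[C@@H](OCc9ccccc9)C2 | intermediate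
23 | anti epoxy alcohol of unit M (carbinol carbon R) | O[C@H](c4ccc(OCc9ccccc9)c(OCc9ccccc9)c4)[C@H]5O[C@@H]5c1c(OCc9ccccc9)c2c(c([C@H](c3ccc(OCc9ccccc9)cc3Br)[C@H](OCc9ccccc9)[C@H](O[Si](c8ccccc8)(c8ccccc8)C(C)(C)C)c3ccc(OCc9ccccc9)c(OCc9ccccc9)c3)c1OCc9ccccc9)O[C@H](c1ccc(OCc9ccccc9)c(OCc9ccccc9)c1)[C@@H](OCc9ccccc9)C2 | intermediate
24 | TBDPS ether of 23 | CC(C)(C)[Si](c8ccccc8)(c8ccccc8)O[C@H](c4ccc(OCc9ccccc9)c(OCc9ccccc9)c4)[C@H]5O[C@@H]5c1c(OCc9ccccc9)c2c(c([C@H](c3ccc(OCc9ccccc9)cc3Br)[C@H](OCc9ccccc9)[C@H](O[Si](c8ccccc8)(c8ccccc8)C(C)(C)C)c3ccc(OCc9ccccc9)c(OCc9ccccc9)c3)c1OCc9ccccc9)O[C@H](c1ccc(OCc9ccccc9)c(OCc9ccccc9)c1)[C@@H](OCc9ccccc9)C2 | intermediate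
25 | 4-bromo-2-hydroxybenzaldehyde | O=Cc1ccc(Br)cc1O | starting material
26 | 4-bromo-2-hydroxy-5-iodobenzaldehyde | O=Cc1cc(I)c(Br)cc1O | intermediate
27 | 2-(benzyloxy)-4-bromo-5-iodobenzaldehyde | O=Cc1cc(I)c(Br)cc1OCc1ccccc1 | intermediate
28 | (E)-1-Ar-3-[2-(benzyloxy)-4-bromo-5-iodophenyl]prop-2-en-1-one | O=C(c2ccc(OCc9ccccc9)c(OCc9ccccc9)c2)/C=C/c1cc(I)c(Br)cc1OCc9ccccc9 | intermediate
29 | Ar[(2S,3R)-3-[2-(benzyloxy)-4-bromo-5-iodophenyl]oxiran-2-yl]methanone | O=C(c2ccc(OCc9ccccc9)c(OCc9ccccc9)c2)[C@H]3O[C@@H]3c1cc(I)c(Br)cc1OCc9ccccc9 | intermediate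
30 | anti epoxy alcohol of unit T (carbinol carbon R) | O[C@H](c2ccc(OCc9ccccc9)c(OCc9ccccc9)c2)[C@H]3O[C@@H]3c1cc(I)c(Br)cc1OCc9ccccc9 | intermediate
31 | TBDPS ether of 30 | CC(C)(C)[Si](c8ccccc8)(c8ccccc8)O[C@H](c2ccc(OCc9ccccc9)c(OCc9ccccc9)c2)[C@H]3O[C@@H]3c1cc(I)c(Br)cc1OCc9ccccc9 | intermediate
32 | open-chain unit T on the iodoarene, (2R,3S,4R): C2–OTBDPS, C3–OH, C4 bearing ArBr | CC(C)(C)[Si](c8ccccc8)(c8ccccc8)O[C@H](c2ccc(OCc9ccccc9)c(OCc9ccccc9)c2)[C@@H](O)[C@@H](c2ccc(OCc9ccccc9)cc2Br)c1cc(I)c(Br)cc1OCc9ccccc9 | intermediate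
33 | C3-O-benzyl ether of 32 | CC(C)(C)[Si](c8ccccc8)(c8ccccc8)O[C@H](c2ccc(OCc9ccccc9)c(OCc9ccccc9)c2)[C@@H](OCc9ccccc9)[C@@H](c2ccc(OCc9ccccc9)cc2Br)c1cc(I)c(Br)cc1OCc9ccccc9 | intermediate
34 | fragment T Grignard reagent (MgCl in place of the iodine of 33) | CC(C)(C)[Si](c8ccccc8)(c8ccccc8)O[C@H](c2ccc(OCc9ccccc9)c(OCc9ccccc9)c2)[C@@H](OCc9ccccc9)[C@@H](c2ccc(OCc9ccccc9)cc2Br)c1cc([Mg]Cl)c(Br)cc1OCc9ccccc9 | intermediate (not isolated)
35 | union product: unit M with C2–OTBDPS and free C3–OH; units T and U with C2–OTBDPS and C3–OBn | CC(C)(C)[Si](c8ccccc8)(c8ccccc8)O[C@H](c1ccc(OCc9ccccc9)c(OCc9ccccc9)c1)[C@@H](OCc9ccccc9)[C@@H](c1ccc(OCc9ccccc9)cc1Br)c1cc([C@@H](c2c(OCc9ccccc9)c3c(c([C@H](c4ccc(OCc9ccccc9)cc4Br)[C@H](OCc9ccccc9)[C@H](O[Si](c8ccccc8)(c8ccccc8)C(C)(C)C)c4ccc(OCc9ccccc9)c(OCc9ccccc9)c4)c2OCc9ccccc9)O[C@H](c2ccc(OCc9ccccc9)c(OCc9ccccc9)c2)[C@@H](OCc9ccccc9)C3)[C@H](O)[C@H](O[Si](c8ccccc8)(c8ccccc8)C(C)(C)C)c2ccc(OCc9ccccc9)c(OCc9ccccc9)c2)c(Br)cc1OCc9ccccc9 | intermediate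
36 | fully protected open-chain compound (three C2–OTBDPS, three C3–OBn) | CC(C)(C)[Si](c8ccccc8)(c8ccccc8)O[C@H](c1ccc(OCc9ccccc9)c(OCc9ccccc9)c1)[C@@H](OCc9ccccc9)[C@@H](c1ccc(OCc9ccccc9)cc1Br)c1cc([C@@H](c2c(OCc9ccccc9)c3c(c([C@H](c4ccc(OCc9ccccc9)cc4Br)[C@H](OCc9ccccc9)[C@H](O[Si](c8ccccc8)(c8ccccc8)C(C)(C)C)c4ccc(OCc9ccccc9)c(OCc9ccccc9)c4)c2OCc9ccccc9)O[C@H](c2ccc(OCc9ccccc9)c(OCc9ccccc9)c2)[C@@H](OCc9ccccc9)C3)[C@H](OCc9ccccc9)[C@H](O[Si](c8ccccc8)(c8ccccc8)C(C)(C)C)c2ccc(OCc9ccccc9)c(OCc9ccccc9)c2)c(Br)cc1OCc9ccccc9 | intermediate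
37 | tris(2-bromoaryl) triol: free C2–OH and C3–OBn in units T, M and U on penta-O-benzylcatechin (key-step precursor) | O[C@H](c1ccc(OCc9ccccc9)c(OCc9ccccc9)c1)[C@@H](OCc9ccccc9)[C@@H](c1ccc(OCc9ccccc9)cc1Br)c1cc([C@@H](c2c(OCc9ccccc9)c3c(c([C@H](c4ccc(OCc9ccccc9)cc4Br)[C@H](OCc9ccccc9)[C@H](O)c4ccc(OCc9ccccc9)c(OCc9ccccc9)c4)c2OCc9ccccc9)O[C@H](c2ccc(OCc9ccccc9)c(OCc9ccccc9)c2)[C@@H](OCc9ccccc9)C3)[C@H](OCc9ccccc9)[C@H](O)c2ccc(OCc9ccccc9)c(OCc9ccccc9)c2)c(Br)cc1OCc9ccccc9 | intermediate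
38 | heptadeca-O-benzyl tetramer (rings C of T, M and U closed; key-step product) | c9ccccc9COc1ccc2c(c1)O[C@H](c1ccc(OCc9ccccc9)c(OCc9ccccc9)c1)[C@@H](OCc9ccccc9)[C@@H]2c1cc2c(cc1OCc9ccccc9)O[C@H](c1ccc(OCc9ccccc9)c(OCc9ccccc9)c1)[C@@H](OCc9ccccc9)[C@@H]2c1c(OCc9ccccc9)c2c(c([C@@H]3c4ccc(OCc9ccccc9)cc4O[C@H](c4ccc(OCc9ccccc9)c(OCc9ccccc9)c4)[C@H]3OCc9ccccc9)c1OCc9ccccc9)O[C@H](c1ccc(OCc9ccccc9)c(OCc9ccccc9)c1)[C@@H](OCc9ccccc9)C2 | intermediate
39 | CNP0263622.1: (2R,3S)-catechin carrying at C6 a 2,3-trans-3,4-trans fisetinidol unit (M, C4→C6), itself carrying a second such unit (T) at its C6, and at C8 a third 2,3-trans-3,4-trans fisetinidol unit (U, C4→C8) | Oc1ccc2c(c1)O[C@H](c1ccc(O)c(O)c1)[C@@H](O)[C@@H]2c1cc2c(cc1O)O[C@H](c1ccc(O)c(O)c1)[C@@H](O)[C@@H]2c1c(O)c2c(c([C@@H]3c4ccc(O)cc4O[C@H](c4ccc(O)c(O)c4)[C@H]3O)c1O)O[C@H](c1ccc(O)c(O)c1)[C@@H](O)C2 | target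

## Step count and risks

Total step count: 31. Longest linear sequence: 20 steps from (+)-catechin (steps 3–9, 11–18 and 27–31). Side branches: steps 1, 2 and 10 (ring A iodide and its Grignard reagent) and steps 19–26 (unit T on the future ring A of unit M).

Steps most likely to fail:

1. Step 30 (threefold ring closure). The closure may stop after one or two rings at the most hindered sites, unreacted aryl bromides may be reduced to aryl C–H, or a benzylic copper alkoxide may be oxidised to the aryl ketone. The fallback sets out from 37 and comes back at 38. The three aryl bromides would be converted by Miyaura borylation (B2pin2, Pd(dppf)Cl2, KOAc, dioxane, 90 °C) into the tris(pinacol boronate) triol F1. Each boronate would then be coupled with its own C2 hydroxyl by oxidative copper-mediated etherification (Chan–Lam coupling: Cu(OAc)2, pyridine, 4 Å molecular sieves, air, CH2Cl2, rt). This forms the same three O1–C8a bonds at room temperature by aryl transfer from boron to divalent copper instead of oxidative addition of an aryl halide.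

2. Step 27 (fragment union). The epoxide on the fully substituted trialkoxyphenyl ring may ionise before it is attacked, giving a ketone by hydride shift or a product without clean inversion. The bulky arylcopper species may also react so slowly that protonation or coupling with 2-iodopropane consumes it. The fallback sets out from 33 and 21 and comes back at 37. Grignard reagent 34 would be quenched with B(OMe)3 and hydrolysed to the arylboronic acid F2. Rhodium-catalysed asymmetric 1,4-addition of F2 to enone 21 (Hayashi–Miyaura reaction: [Rh(cod)OH]2, the BINAP enantiomer that gives the required C4 configuration, dioxane/H2O, 60 °C) would give the β,β-diaryl ketone F3 without any epoxide. Hydroxylation of its potassium enolate (KN(SiMe3)2, then the matching enantiomer of (camphorsulfonyl)oxaziridine, THF, −78 °C) would give the α-hydroxy ketone F4. Benzylation under neutral conditions (BnBr, Ag2O) would give the α-benzyloxy ketone F5. Chelation-controlled reduction with Zn(BH4)2 would give the anti alcohol F6, in which unit M already has its free C2 hydroxyl. Bu4NF would then remove the two remaining silyl groups and rejoin the route at 37.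

3. Step 16 (asymmetric epoxidation of the most congested enone). Peroxide addition may be slow and poorly face-selective because the polypeptide helix cannot bind the bulky, electron-rich enone, so that both trans-epoxide diastereomers form. The fallback sets out from 21 and comes back at 24. Corey–Bakshi–Shibata reduction of the enone (B-methyl oxazaborolidine, BH3·SMe2; the catalyst enantiomer that gives the S carbinol) would give the allylic alcohol F7. Silylation (TBDPSCl, imidazole, DMF) would give its silyl ether F8. Shi epoxidation with the D-fructose-derived ketone (KHSO5, K2CO3, MeCN/dimethoxymethane/H2O, 0 °C), whose face selectivity rests on the trans-alkene and not on a bound enone, would then give epoxide 24 directly, so that 22 and 23 are bypassed.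

## Further compounds

F1 | step 30 | tris(pinacol boronate) triol (each Br of 37 replaced by 4,4,5,5-tetramethyl-1,3,2-dioxaborolan-2-yl) | O[C@H](c1ccc(OCc9ccccc9)c(OCc9ccccc9)c1)[C@@H](OCc9ccccc9)[C@@H](c1ccc(OCc9ccccc9)cc1B5OC(C)(C)C(C)(C)O5)c1cc([C@@H](c2c(OCc9ccccc9)c3c(c([C@H](c4ccc(OCc9ccccc9)cc4B5OC(C)(C)C(C)(C)O5)[C@H](OCc9ccccc9)[C@H](O)c4ccc(OCc9ccccc9)c(OCc9ccccc9)c4)c2OCc9ccccc9)O[C@H](c2ccc(OCc9ccccc9)c(OCc9ccccc9)c2)[C@@H](OCc9ccccc9)C3)[C@H](OCc9ccccc9)[C@H](O)c2ccc(OCc9ccccc9)c(OCc9ccccc9)c2)c(B5OC(C)(C)C(C)(C)O5)cc1OCc9ccccc9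
F2 | step 27 | arylboronic acid from 33 (B(OH)2 in place of I) | CC(C)(C)[Si](c8ccccc8)(c8ccccc8)O[C@H](c2ccc(OCc9ccccc9)c(OCc9ccccc9)c2)[C@@H](OCc9ccccc9)[C@@H](c2ccc(OCc9ccccc9)cc2Br)c1cc(B(O)O)c(Br)cc1OCc9ccccc9
F3 | step 27 | β,β-diaryl ketone of unit M (C4 set, C3 as CH2, C2 as ketone) | CC(C)(C)[Si](c8ccccc8)(c8ccccc8)O[C@H](c1ccc(OCc9ccccc9)c(OCc9ccccc9)c1)[C@@H](OCc9ccccc9)[C@@H](c1ccc(OCc9ccccc9)cc1Br)c1cc([C@@H](c2c(OCc9ccccc9)c3c(c([C@H](c4ccc(OCc9ccccc9)cc4Br)[C@H](OCc9ccccc9)[C@H](O[Si](c8ccccc8)(c8ccccc8)C(C)(C)C)c4ccc(OCc9ccccc9)c(OCc9ccccc9)c4)c2OCc9ccccc9)O[C@H](c2ccc(OCc9ccccc9)c(OCc9ccccc9)c2)[C@@H](OCc9ccccc9)C3)CC(=O)c2ccc(OCc9ccccc9)c(OCc9ccccc9)c2)c(Br)cc1OCc9ccccc9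
F4 | step 27 | α-hydroxy ketone of unit M (C3–OH) | CC(C)(C)[Si](c8ccccc8)(c8ccccc8)O[C@H](c1ccc(OCc9ccccc9)c(OCc9ccccc9)c1)[C@@H](OCc9ccccc9)[C@@H](c1ccc(OCc9ccccc9)cc1Br)c1cc([C@@H](c2c(OCc9ccccc9)c3c(c([C@H](c4ccc(OCc9ccccc9)cc4Br)[C@H](OCc9ccccc9)[C@H](O[Si](c8ccccc8)(c8ccccc8)C(C)(C)C)c4ccc(OCc9ccccc9)c(OCc9ccccc9)c4)c2OCc9ccccc9)O[C@H](c2ccc(OCc9ccccc9)c(OCc9ccccc9)c2)[C@@H](OCc9ccccc9)C3)[C@H](O)C(=O)c2ccc(OCc9ccccc9)c(OCc9ccccc9)c2)c(Br)cc1OCc9ccccc9
F5 | step 27 | α-benzyloxy ketone of unit M (C3–OBn) | CC(C)(C)[Si](c8ccccc8)(c8ccccc8)O[C@H](c1ccc(OCc9ccccc9)c(OCc9ccccc9)c1)[C@@H](OCc9ccccc9)[C@@H](c1ccc(OCc9ccccc9)cc1Br)c1cc([C@@H](c2c(OCc9ccccc9)c3c(c([C@H](c4ccc(OCc9ccccc9)cc4Br)[C@H](OCc9ccccc9)[C@H](O[Si](c8ccccc8)(c8ccccc8)C(C)(C)C)c4ccc(OCc9ccccc9)c(OCc9ccccc9)c4)c2OCc9ccccc9)O[C@H](c2ccc(OCc9ccccc9)c(OCc9ccccc9)c2)[C@@H](OCc9ccccc9)C3)[C@H](OCc9ccccc9)C(=O)c2ccc(OCc9ccccc9)c(OCc9ccccc9)c2)c(Br)cc1OCc9ccccc9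
F6 | step 27 | alcohol with free C2–OH in unit M and C2–OTBDPS still on units T and U | CC(C)(C)[Si](c8ccccc8)(c8ccccc8)O[C@H](c1ccc(OCc9ccccc9)c(OCc9ccccc9)c1)[C@@H](OCc9ccccc9)[C@@H](c1ccc(OCc9ccccc9)cc1Br)c1cc([C@@H](c2c(OCc9ccccc9)c3c(c([C@H](c4ccc(OCc9ccccc9)cc4Br)[C@H](OCc9ccccc9)[C@H](O[Si](c8ccccc8)(c8ccccc8)C(C)(C)C)c4ccc(OCc9ccccc9)c(OCc9ccccc9)c4)c2OCc9ccccc9)O[C@H](c2ccc(OCc9ccccc9)c(OCc9ccccc9)c2)[C@@H](OCc9ccccc9)C3)[C@H](OCc9ccccc9)[C@H](O)c2ccc(OCc9ccccc9)c(OCc9ccccc9)c2)c(Br)cc1OCc9ccccc9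
F7 | step 16 | (S)-allylic alcohol from enone 21 (E-alkene kept) | O[C@H](c4ccc(OCc9ccccc9)c(OCc9ccccc9)c4)/C=C/c1c(OCc9ccccc9)c2c(c([C@H](c3ccc(OCc9ccccc9)cc3Br)[C@H](OCc9ccccc9)[C@H](O[Si](c8ccccc8)(c8ccccc8)C(C)(C)C)c3ccc(OCc9ccccc9)c(OCc9ccccc9)c3)c1OCc9ccccc9)O[C@H](c1ccc(OCc9ccccc9)c(OCc9ccccc9)c1)[C@@H](OCc9ccccc9)C2
F8 | step 16 | TBDPS ether of F7 | CC(C)(C)[Si](c8ccccc8)(c8ccccc8)O[C@H](c4ccc(OCc9ccccc9)c(OCc9ccccc9)c4)/C=C/c1c(OCc9ccccc9)c2c(c([C@H](c3ccc(OCc9ccccc9)cc3Br)[C@H](OCc9ccccc9)[C@H](O[Si](c8ccccc8)(c8ccccc8)C(C)(C)C)c3ccc(OCc9ccccc9)c(OCc9ccccc9)c3)c1OCc9ccccc9)O[C@H](c1ccc(OCc9ccccc9)c(OCc9ccccc9)c1)[C@@H](OCc9ccccc9)C2
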